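All runs stem from a simulated flask on assumed constants; scatter was added.

The earlier teal run, Za (substrate) with 0.60 equiv of Zb (reagent), still shows 82 % of its Za at 4.00 min, and the green flask carries twice that Zb but has been followed for seconds.

| setting | green | teal | flask |
|---|---|---|---|
| Za | 0.018 M | 0.018 M | 0.018 M |
| Zb | 1.2 equiv | 0.60 equiv | 1.20 equiv |
| remark | the very flask that is asked about, followed so far | run made earlier |  |
| time |  |  | 5.0 min |

green run (percent of the Za charged)

| time / s | Zf / % | Zd / % | Zc / % | Ze / % | Za / % |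
|---|---|---|---|---|---|
| 10.0 | 0 | 3 | 0 | 0 | 95 |
| 15.0 | 0 | 1 | 4 | 0 | 91 |
| 25.0 | 1 | 0 | 5 | 0 | 96 |

teal run (percent of the Za charged)

| time / min | Zf / % | Zd / % | Zc / % | Ze / % | Za / % |
|---|---|---|---|---|---|
| 0.417 | 0 | 5 | 4 | 0 | 95 |
| 1.33 | 2 | 1 | 7 | 1 | 92 |
| 2.50 | 0 | 6 | 12 | 5 | 87 |
| 4.00 | 4 | 6 | 11 | 1 | 82 |

(scatter of a reading: 2 percentage points)

- the analysis behind the earlier runs scatters by 2 percentage points, standard deviation

* where most of what was charged as Za, at 5.0 min is found (Za / Zf / Zd / Ze / Zc)
* the largest share itself, whichever of these holds it, in percent of the Za charged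

I carry one quantity, κ, the pseudo-first-order constant of Za per equivalent of Zb present, at this Za charge. I assume Za decays as exp(−κ·m·t), with m the mean equivalents of Zb, and that each Za lost takes one Zb. Teal then has m = 0.510, so κ = 0.0973 min⁻¹ per equivalent.

At the early end of the green flask, Zb stands at its charge, the time constant is 8.57 min, and Za at 5.0 min comes to 55.8 %. But Zb does not stay at its charge. Joining the late end, with m taken from the Za lost and reckoned twice over, gives m = 1.01 and Za 61.3 %. The objection is the scatter of 2 percentage points on that one teal reading: one standard deviation lower gives Za 57.7 %. Even that exceeds 0.5 of the charge, so on this reckoning Za holds more of the green flask's charge than the products together, and I commit to Za near 61.3 %.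

The forecast says Za at 62 %, adding that “A higher order in Zb would lower this value”.

The flask gives Za at 57.8 %.

    Za + Zb → Zc (k = 0.0829 L mol⁻¹ s⁻¹)
    Za + Zb → Zd (k = 0.0309 L mol⁻¹ s⁻¹)
    Zb + Zc → Ze (k = 0.210 L mol⁻¹ s⁻¹)
    Zb + Zd → Ze (k = 0.0716 L mol⁻¹ s⁻¹)
    Zc → Zf (k = 0.00111 s⁻¹)

On this flask, 54.0 % of the Zb charge remains at 5.0 min, so the mean of its two ends is 0.924 equivalents and κ read here is 0.119 min⁻¹ per equivalent, above the 0.0973 min⁻¹ per equivalent from teal. The neighbour charged with 3.00 equiv of Zb keeps 59.7 % of its own charge, a mean of its two ends of 2.40 equivalents, so the κ read on this flask puts its Za at 24.2 %. That neighbour holds 24.6 % Za, and Ze takes the largest share, at 45.4 %.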